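**Retrosynthetic overview**

1. Target 16 is genistein with an (E)-4-hydroxy-3-methylbut-2-enyl group at C6; fluoride releases it from the bis-silyl ether 15.
2. Feature used: ring A is an acylphloroglucinol in which C5 and C7 are at the carbonyl oxidation level and C6, between them, is the α-carbon of an ester that already carries the side chain; C4a, C8a and C8 are C3, C2 and the 2-methyl carbon of a 4-pyranone (ring C).
3. Key disconnection: C7–C8 (lateral Claisen) and C5–C6 (Dieckmann-type closure), leading to pyranone ester 8 and hexenoate 13, joined in one flask.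
4. 8 comes from C-acylation of methyl acetoacetate with arylacetyl chloride 4, then Me2NCH(OMe)2 supplies C2 and closes ring C. 13 comes from an (E)-selective Wittig reaction of methyl 4-oxobutanoate, Luche reduction and silylation.
5. Ring order: ring B is bought with 1, ring C is closed in step 4, ring A in step 8.

Key step: step 8

Remark: the SMILES is read as the (E)-alkene (CH2OH trans to the benzylic CH2). The target has no stereocentre, so this geometry is the only stereochemical element; it is set in step 5. Isoflavone numbering is used throughout (O1, C2, C3, C4, C4a, C5–C8, C8a).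

**Route**

Step 1
Reactants: 1 4-hydroxyphenylacetic acid
Product: 3 4-(triisopropylsilyloxy)phenylacetic acid, via triisopropylsilyl 4-(triisopropylsilyloxy)phenylacetate 2 (not isolated)
Conditions: TIPSCl (2.3 equiv), imidazole, DMF, rt; then K2CO3, MeOH–H2O, rt, short contact; 1 M HCl to pH 3, 0 °C
Reagents that add atoms: triisopropylsilyl chloride, CC(C)[Si](Cl)(C(C)C)C(C)C
Why: Imidazole-mediated silylation converts both the phenol and the acid into silyl derivatives, and the silyl ester, far more labile than the hindered aryl silyl ether, is then cleaved selectively by mild carbonate solvolysis (silyl protection with selective silyl ester hydrolysis).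

Step 2
Reactants: 3 4-(triisopropylsilyloxy)phenylacetic acid
Product: 4 4-(triisopropylsilyloxy)phenylacetyl chloride
Conditions: (COCl)2 (1.3 equiv), cat. DMF, CH2Cl2, 0 °C → rt; evaporate, use crude
Reagents that add atoms: oxalyl chloride, O=C(Cl)C(=O)Cl
Why: Acid chloride formation through the Vilsmeier-type chloroiminium intermediate proceeds at or below room temperature, and the hindered aryl TIPS ether should tolerate the short exposure to HCl.

Step 3
Reactants: 4 4-(triisopropylsilyloxy)phenylacetyl chloride; 5 methyl acetoacetate
Product: 6 methyl 2-acetyl-3-oxo-4-[4-(triisopropylsilyloxy)phenyl]butanoate (enolised tricarbonyl)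
Conditions: 5, MgCl2 (1 equiv), pyridine (2 equiv), CH2Cl2, 0 °C; then 4, 0 °C → rt; cold 1 M HCl
Reagents that add atoms: none
Why: Rathke-type soft enolisation: MgCl2 and pyridine generate the chelated magnesium enolate of the β-keto ester, which is acylated on carbon, and the chelated tricarbonyl product is shielded from O-acylation and from a second acylation.

Step 4
Reactants: 6 methyl 2-acetyl-3-oxo-4-[4-(triisopropylsilyloxy)phenyl]butanoate
Product: 8 methyl 2-methyl-4-oxo-5-[4-(triisopropylsilyloxy)phenyl]-4H-pyran-3-carboxylate, via enaminone 7 (not isolated)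
Conditions: Me2NCH(OMe)2 (1.2 equiv), PhMe, 70 °C; then AcOH, 60 °C
Reagents that add atoms: N,N-dimethylformamide dimethyl acetal, COC(OC)N(C)C
Why: The amide acetal condenses at the benzylic ketone methylene, the most reactive CH2 of 6, and the enol oxygen of the acetyl group then closes ring C by addition–elimination on the enaminone with loss of dimethylamine, the same aminomethylenation–cyclisation that turns deoxybenzoins into isoflavones and 2-acyl-1,3-diones into fused 4-pyranones; the new CH becomes C2 and no stereocentre is formed.

Step 5
Reactants: 9 methyl 4-oxobutanoate; 10 2-(triphenylphosphoranylidene)propanal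
Product: 11 methyl (E)-5-methyl-6-oxohex-4-enoate
Conditions: PhMe, 90 °C
Reagents that add atoms: none
Why: Wittig olefination with the stabilised α-methyl formyl ylide passes through the late, product-like transition state typical of stabilised ylides and should give the (E)-2-methyl enal with the formyl group trans to the chain, while the methyl ester is inert to the ylide.

Step 6
Reactants: 11 methyl (E)-5-methyl-6-oxohex-4-enoate
Product: 12 methyl (E)-6-hydroxy-5-methylhex-4-enoate
Conditions: NaBH4, CeCl3·7H2O, MeOH, 0 °C
Reagents that add atoms: none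
Why: Luche reduction: NaBH4 with CeCl3 reduces the conjugated aldehyde in 1,2-fashion at 0 °C without reducing the methyl ester or touching the alkene geometry.

Step 7
Reactants: 12 methyl (E)-6-hydroxy-5-methylhex-4-enoate
Product: 13 methyl (E)-6-(tert-butyldimethylsilyloxy)-5-methylhex-4-enoate
Conditions: TBSCl, imidazole, DMF, rt
Reagents that add atoms: tert-butyldimethylsilyl chloride, CC(C)(C)[Si](C)(C)Cl
Why: Imidazole-mediated silylation of the unhindered primary allylic alcohol gives the TBS ether, which withstands the amide base of the next step.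

Step 8
Reactants: 8 methyl 2-methyl-4-oxo-5-[4-(triisopropylsilyloxy)phenyl]-4H-pyran-3-carboxylate; 13 methyl (E)-6-(tert-butyldimethylsilyloxy)-5-methylhex-4-enoate
Product: 15 6-[(E)-4-(tert-butyldimethylsilyloxy)-3-methylbut-2-enyl]-5,7-dihydroxy-4'-(triisopropylsilyloxy)isoflavone, via pyranone ketone 14 (not isolated)
Conditions: 8, LiN(SiMe3)2 (1.1 equiv), THF, −78 °C; 13 (1.2 equiv), −78 → −20 °C; LiN(SiMe3)2 (3.4 equiv) dropwise, −20 °C → rt; aq. NH4Cl
Reagents that add atoms: none
Why: Proposed new method: the 2-methyl group of 8 is vinylogously acidic through both C4=O and the C3 ester, so one equivalent of LiN(SiMe3)2 gives the lithium dienolate, whose exocyclic carbon attacks the ester carbonyl of 13 (bond C7–C8, lateral Claisen condensation); the resulting ketone 14 is at once deprotonated to its extended enolate, which is why the rest of the base is fed in only after the ester. Further amide then removes a C6 proton of that enolate, and the C6 carbanion adds to the ring ester carbonyl C5 and expels methoxide (bond C5–C6, Dieckmann-type 6-exo-trig closure of the carbocyclic ring A); two enolisations of the resulting cyclohexenedione give the aromatic 5,7-diol, which makes the sequence irreversible. The closest known reaction types are the lateral acylation of 2-methyl-4-pyranone and 2-methylchromone anions and the Claisen–Dieckmann condensation of ortho-toluate anions with esters to naphthalene-1,3-diols; running both on a 4-pyranone-3-carboxylate in one flask has not been shown. No stereocentre is formed, and the (E)-alkene is not touched because neither carbanion is allylic to it. The step needs carbon rather than oxygen acylation in the closure (oxygen attack of the C7 enolate would give a fused 2-pyranone), which the excess of strong base should secure by forming the more nucleophilic C6 carbanion; it also needs acylation rather than enolisation of 13, which the order of addition and the proton-shuttling amine HN(SiMe3)2 should secure. C6 is fixed as the ester α-carbon, so a C6 versus C8 alkylation question cannot arise.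

Step 9
Reactants: 15 6-[(E)-4-(tert-butyldimethylsilyloxy)-3-methylbut-2-enyl]-5,7-dihydroxy-4'-(triisopropylsilyloxy)isoflavone
Product: 16 5,7-dihydroxy-3-(4-hydroxyphenyl)-6-[(E)-4-hydroxy-3-methylbut-2-enyl]chromen-4-one
Conditions: Bu4NF (3 equiv), AcOH (3 equiv), THF, 0 °C → rt
Reagents that add atoms: none
Why: Fluoride-induced desilylation removes the aryl TIPS ether and the primary TBS ether in one operation, and the acetic acid buffer keeps the phenoxides protonated so that the base-sensitive ring C is not opened and the (E)-allylic alcohol is released unchanged.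

**Compound list**

1 | 4-hydroxyphenylacetic acid | OC(=O)Cc1ccc(O)cc1 | starting material
2 | triisopropylsilyl 4-(triisopropylsilyloxy)phenylacetate | CC(C)[Si](OC(=O)Cc1ccc(O[Si](C(C)C)(C(C)C)C(C)C)cc1)(C(C)C)C(C)C | intermediate
3 | 4-(triisopropylsilyloxy)phenylacetic acid | OC(=O)Cc1ccc(O[Si](C(C)C)(C(C)C)C(C)C)cc1 | intermediate
4 | 4-(triisopropylsilyloxy)phenylacetyl chloride | O=C(Cl)Cc1ccc(O[Si](C(C)C)(C(C)C)C(C)C)cc1 | intermediate
5 | methyl acetoacetate | COC(=O)CC(C)=O | starting material
6 | methyl 2-acetyl-3-oxo-4-[4-(triisopropylsilyloxy)phenyl]butanoate (keto form drawn; C2 is configurationally labile) | COC(=O)C(C(C)=O)C(=O)Cc1ccc(O[Si](C(C)C)(C(C)C)C(C)C)cc1 | intermediate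
7 | methyl (E)-2-acetyl-5-(dimethylamino)-3-oxo-4-[4-(triisopropylsilyloxy)phenyl]pent-4-enoate (push–pull alkene, geometry labile) | COC(=O)C(C(C)=O)C(=O)/C(=C/N(C)C)c1ccc(O[Si](C(C)C)(C(C)C)C(C)C)cc1 | intermediate
8 | methyl 2-methyl-4-oxo-5-[4-(triisopropylsilyloxy)phenyl]-4H-pyran-3-carboxylate | COC(=O)c1c(C)occ(-c2ccc(O[Si](C(C)C)(C(C)C)C(C)C)cc2)c1=O | intermediate
9 | methyl 4-oxobutanoate | COC(=O)CCC=O | starting material
10 | 2-(triphenylphosphoranylidene)propanal | CC(C=O)=P(c1ccccc1)(c1ccccc1)c1ccccc1 | starting material
11 | methyl (E)-5-methyl-6-oxohex-4-enoate | COC(=O)CC/C=C(\C)C=O | intermediate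
12 | methyl (E)-6-hydroxy-5-methylhex-4-enoate | COC(=O)CC/C=C(\C)CO | intermediate
13 | methyl (E)-6-(tert-butyldimethylsilyloxy)-5-methylhex-4-enoate | COC(=O)CC/C=C(\C)CO[Si](C)(C)C(C)(C)C | intermediate
14 | methyl 2-[(E)-7-(tert-butyldimethylsilyloxy)-6-methyl-2-oxohept-5-enyl]-4-oxo-5-[4-(triisopropylsilyloxy)phenyl]-4H-pyran-3-carboxylate | COC(=O)c1c(CC(=O)CC/C=C(\C)CO[Si](C)(C)C(C)(C)C)occ(-c2ccc(O[Si](C(C)C)(C(C)C)C(C)C)cc2)c1=O | intermediate
15 | 6-[(E)-4-(tert-butyldimethylsilyloxy)-3-methylbut-2-enyl]-5,7-dihydroxy-4'-(triisopropylsilyloxy)isoflavone | C/C(=C\Cc1c(O)cc2occ(-c3ccc(O[Si](C(C)C)(C(C)C)C(C)C)cc3)c(=O)c2c1O)CO[Si](C)(C)C(C)(C)C | intermediate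
16 | 5,7-dihydroxy-3-(4-hydroxyphenyl)-6-[(E)-4-hydroxy-3-methylbut-2-enyl]chromen-4-one | C/C(=C\Cc1c(O)cc2occ(-c3ccc(O)cc3)c(=O)c2c1O)CO | target

**Totals**

Total step count: 9.
Longest linear sequence: 6 steps (steps 1, 2, 3, 4, 8, 9); the side-chain branch is steps 5, 6, 7, then 8 and 9.

**Steps most likely to fail**

1. Step 8 (proposed new method). Three processes may defeat it:
 - the amide base may enolise ester 13 faster than the stabilised dienolate of 8 acylates it, so the lateral Claisen stalls;
 - the closure may run through the enolate oxygen at C7 (lactone formation) or stop at the ketone stage, because the C6 carbanion is not reached with LiN(SiMe3)2;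
 - methoxide set free in the flask may add to the unsubstituted pyranone position (later C2) and open ring C.

 Fallback, setting out from 13 and 8 and returning at 15: the acyl donor is changed and the two C–C bond formations are separated, each being an established reaction type. Ester 13 is converted with MeNH(OMe)·HCl and i-PrMgCl (THF, −20 °C) into the Weinreb amide (E)-6-(tert-butyldimethylsilyloxy)-N-methoxy-N,5-dimethylhex-4-enamide F1. The lithium dienolate of 8 (LiN(SiMe3)2, 1.05 equiv, THF, −78 °C) is acylated with F1; the chelated tetrahedral adduct keeps the carbonyl masked until the quench, so no excess base is needed and ketone 14 is isolated. Ketone 14 is then treated with LiN(i-Pr)2 (3 equiv, THF, −78 → 0 °C). With no external ester competing for base, the dianion should close ring A by intramolecular Claisen condensation, as ortho-(2-oxoalkyl)benzoates do on the way to naphthalene-1,3-diols, and give 15.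

2. Step 4. Three processes may interfere:
 - the acetal may condense at the acetyl methyl group instead of the benzylic methylene, giving the isomeric pyranone;
 - it may O-methylate the acidic enol or cleave the acetyl group by retro-Claisen attack of the liberated amine;
 - a second condensation may occur at the activated 2-methyl group of 8.

 Fallback, setting out from 5 and returning at 8: the aryl group is attached to a preformed pyranone by cross-coupling. Methyl acetoacetate 5 is C-acetylated (AcCl, MgCl2, pyridine, CH2Cl2) to methyl 2-acetyl-3-oxobutanoate F2, in which both methyl ketones are equivalent. Me2NCH(OMe)2 gives the enaminone methyl (E)-2-acetyl-5-(dimethylamino)-3-oxopent-4-enoate F3, which is not isolated. Iodine in CHCl3 with pyridine induces iodocyclisation, as in the 3-iodochromone synthesis from enaminones, to methyl 5-iodo-2-methyl-4-oxo-4H-pyran-3-carboxylate F4. Suzuki–Miyaura coupling of F4 with 4-hydroxyphenylboronic acid (Pd(PPh3)4, K3PO4, dioxane–H2O, 70 °C) gives methyl 5-(4-hydroxyphenyl)-2-methyl-4-oxo-4H-pyran-3-carboxylate F5. Silylation (TIPSCl, imidazole, DMF) then gives 8.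

3. Step 3. The arylacetyl chloride may lose HCl to the arylketene under the amine base (dimerisation, O-acylation), and the unsymmetrical tricarbonyl may lose an acyl group on work-up.

 Fallback, setting out from 4 and returning at 6: the order of the two acylations is reversed. Acid chloride 4 acylates Meldrum's acid (pyridine, CH2Cl2, 0 °C) to 5-{1-hydroxy-2-[4-(triisopropylsilyloxy)phenyl]ethylidene}-2,2-dimethyl-1,3-dioxane-4,6-dione F6. Methanolysis in refluxing MeOH gives the β-keto ester methyl 3-oxo-4-[4-(triisopropylsilyloxy)phenyl]butanoate F7. Its magnesium enolate (MgCl2, pyridine, CH2Cl2) is C-acetylated with acetyl chloride to give 6.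

**Further compounds**

F1 | step 8 | (E)-6-(tert-butyldimethylsilyloxy)-N-methoxy-N,5-dimethylhex-4-enamide | CON(C)C(=O)CC/C=C(\C)CO[Si](C)(C)C(C)(C)C
F2 | step 4 | methyl 2-acetyl-3-oxobutanoate | COC(=O)C(C(C)=O)C(C)=O
F3 | step 4 | methyl (E)-2-acetyl-5-(dimethylamino)-3-oxopent-4-enoate | COC(=O)C(C(C)=O)C(=O)/C=C/N(C)C
F4 | step 4 | methyl 5-iodo-2-methyl-4-oxo-4H-pyran-3-carboxylate | COC(=O)c1c(C)occ(I)c1=O
F5 | step 4 | methyl 5-(4-hydroxyphenyl)-2-methyl-4-oxo-4H-pyran-3-carboxylate | COC(=O)c1c(C)occ(-c2ccc(O)cc2)c1=O
F6 | step 3 | 5-{1-hydroxy-2-[4-(triisopropylsilyloxy)phenyl]ethylidene}-2,2-dimethyl-1,3-dioxane-4,6-dione | CC1(C)OC(=O)C(=C(O)Cc2ccc(O[Si](C(C)C)(C(C)C)C(C)C)cc2)C(=O)O1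
F7 | step 3 | methyl 3-oxo-4-[4-(triisopropylsilyloxy)phenyl]butanoate | COC(=O)CC(=O)Cc1ccc(O[Si](C(C)C)(C(C)C)C(C)C)cc1
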